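**Retrosynthetic overview**

- Target 26 is the (2R)-flavanone with 5,7,4′-trihydroxy and 6,3′,5′-triprenyl substitution. Removal of three methoxymethyl (MOM) ethers and enantioselective conjugate hydride delivery to C2 lead back to the achiral flavone 23.
- Ring C of 23 is cut at O1–C8a, C4–C4a and O1–C2, which gives a ring A aryne (from silyl triflate 14) and a ring B arylpropiolic acid (20).
- The strategy rests on this feature: in ring A the ether oxygen O1 and the acyl carbon C4 sit on the adjacent carbons C8a and C4a, and C4a is flanked by the oxygen-bearing C5. An aryne across C4a–C8a, polarised by that oxygen, takes up the acid as O at C8a and acyl at C4a, so the prenyl group lands at C6 with no choice between phenols.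
- 14 comes from phloroglucinol through the symmetrical phenol 7 (carbamate-directed ortho-silylation, triflation); 20 comes from 4-iodophenol (two successive ortho-prenylations, coupling with propiolic acid).
- Rings A and B are bought; ring C is the only ring formed (step 12).

Key step: step 12

Assumption: the sense of induction of ligated CuH on a flavone is not established, so (R)-DTBM-SEGPHOS is written provisionally; the ligand antipode that gives 2R is fixed by a trial on 23.

Prenyl = 3-methylbut-2-en-1-yl throughout.

**Route**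

Step 1
Reactants: 1 phloroglucinol
Product: 2 3,5-bis(methoxymethoxy)phenol
Conditions: MOMCl (2 equiv), i-Pr2NEt, DMF, 0 °C → rt; chromatography
Reagents that add atoms: chloromethyl methyl ether, COCCl
Why: Williamson-type O-alkylation of two of the three equivalent phenols gives a statistical mixture from which the bis-ether is separated, the mono-ether being resubmitted.

Step 2
Reactants: 2 3,5-bis(methoxymethoxy)phenol
Product: 3 [3,5-bis(methoxymethoxy)phenoxy]triisopropylsilane
Conditions: TIPSCl, imidazole, DMF, rt
Reagents that add atoms: chlorotriisopropylsilane, CC(C)[Si](Cl)(C(C)C)C(C)C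
Why: Imidazole-promoted O-silylation covers the last phenol with a bulky group that neither directs lithiation nor is attacked by n-BuLi.

Step 3
Reactants: 3 [3,5-bis(methoxymethoxy)phenoxy]triisopropylsilane; 4 prenyl bromide
Product: 6 [3,5-bis(methoxymethoxy)-4-prenylphenoxy]triisopropylsilane, via aryllithium 5 (not isolated)
Conditions: n-BuLi, THF, 0 °C; then 4, 0 °C → rt
Reagents that add atoms: none
Why: Directed ortho-metalation removes the proton flanked by the two chelating MOM ethers, and aryllithium 5 is alkylated by SN2 displacement at the primary allylic bromide.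

Step 4
Reactants: 6 [3,5-bis(methoxymethoxy)-4-prenylphenoxy]triisopropylsilane
Product: 7 3,5-bis(methoxymethoxy)-4-prenylphenol
Conditions: Bu4NF, AcOH, THF, 0 °C → rt
Reagents that add atoms: none
Why: Fluoride-induced cleavage of the aryl silyl ether under acetic acid buffering leaves the acetals and the alkene untouched.

Step 5
Reactants: 7 3,5-bis(methoxymethoxy)-4-prenylphenol
Product: 8 3,5-bis(methoxymethoxy)-4-prenylphenyl N-isopropylcarbamate
Conditions: i-PrNCO, Et3N (cat.), CH2Cl2, rt
Reagents that add atoms: isopropyl isocyanate, CC(C)N=C=O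
Why: Base-catalysed addition of the phenol to the isocyanate (carbamoylation) installs a strong ortho-directing group that can later be removed by mild E1cB cleavage.

Step 6
Reactants: 8 3,5-bis(methoxymethoxy)-4-prenylphenyl N-isopropylcarbamate
Product: 12 3,5-bis(methoxymethoxy)-4-prenyl-2-(trimethylsilyl)phenyl N-isopropylcarbamate, via N-silyl carbamate 9 (not isolated), via lithiated N-silyl carbamate 10 (not isolated), via C-silylated N-silyl carbamate 11 (not isolated)
Conditions: TBSOTf, TMEDA, Et2O, 0 °C → rt; n-BuLi, TMEDA, −78 °C; TMSCl, −78 °C → rt; cold aq NaHSO4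
Reagents that add atoms: chlorotrimethylsilane, C[Si](C)(C)Cl
Why: After in situ N-silylation, carbamate-directed ortho-metalation occurs at one of the two equivalent C–H positions lying between the carbamate and a MOM ether (the third position carries the prenyl group), the aryllithium is trapped by TMSCl, and the N–Si bond is hydrolysed on work-up.

Step 7
Reactants: 12 3,5-bis(methoxymethoxy)-4-prenyl-2-(trimethylsilyl)phenyl N-isopropylcarbamate
Product: 14 3,5-bis(methoxymethoxy)-4-prenyl-2-(trimethylsilyl)phenyl trifluoromethanesulfonate, via silylphenol 13 (not isolated)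
Conditions: DBU, Et2NH, MeCN, 40 °C; then PhNTf2, rt
Reagents that add atoms: N-phenylbis(trifluoromethanesulfonimide), O=S(=O)(N(c1ccccc1)S(=O)(=O)C(F)(F)F)C(F)(F)F
Why: DBU triggers E1cB fragmentation of the carbamate to isopropyl isocyanate (scavenged by Et2NH) and the phenoxide of 13, which is O-triflated by PhNTf2 in the same flask.

Step 8
Reactants: 15 4-iodophenol; 4 prenyl bromide
Product: 16 4-iodo-2-prenylphenol
Conditions: NaH (1.1 equiv), toluene, 0 °C → rt; then 4 (1.05 equiv), rt; chromatography
Reagents that add atoms: none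
Why: ortho-Selective C-alkylation of the tightly ion-paired sodium phenoxide in a non-polar solvent (para position blocked by iodine) gives the ortho-prenyl dienone, which rearomatises to the phenol, the minor O-prenyl ether being removed by chromatography.

Step 9
Reactants: 16 4-iodo-2-prenylphenol; 4 prenyl bromide
Product: 17 4-iodo-2,6-diprenylphenol
Conditions: NaH (1.1 equiv), toluene, 0 °C → rt; then 4 (1.1 equiv), rt → 40 °C; chromatography
Reagents that add atoms: none
Why: The same ortho-selective C-alkylation of the sodium phenoxide in toluene is repeated at the one remaining ortho position, again followed by rearomatisation.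

Step 10
Reactants: 17 4-iodo-2,6-diprenylphenol
Product: 18 5-iodo-2-(methoxymethoxy)-1,3-diprenylbenzene
Conditions: NaH, MOMCl, THF/DMF, 0 °C → rt
Reagents that add atoms: chloromethyl methyl ether, COCCl
Why: Williamson-type O-alkylation of the hindered sodium phenoxide with the small, reactive chloromethyl ether masks the phenol that would otherwise add to the aryne.

Step 11
Reactants: 18 5-iodo-2-(methoxymethoxy)-1,3-diprenylbenzene; 19 propiolic acid
Product: 20 3-[4-(methoxymethoxy)-3,5-diprenylphenyl]prop-2-ynoic acid
Conditions: Pd(PPh3)4 (cat.), DBU, DMSO, rt; then cold dilute citric acid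
Reagents that add atoms: none
Why: Copper-free Sonogashira-type coupling of the aryl iodide with propiolic acid at zerovalent palladium proceeds at room temperature, where decarboxylation of the arylpropiolate is slow.

Step 12
Reactants: 14 3,5-bis(methoxymethoxy)-4-prenyl-2-(trimethylsilyl)phenyl trifluoromethanesulfonate; 20 3-[4-(methoxymethoxy)-3,5-diprenylphenyl]prop-2-ynoic acid
Product: 23 5,7-bis(methoxymethoxy)-2-[4-(methoxymethoxy)-3,5-diprenylphenyl]-6-prenyl-4H-chromen-4-one, via aryne 21 (not isolated), via hydroxyaryl ynone 22 (not isolated)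
Conditions: CsF (4 equiv), THF, 125 °C, sealed tube (14 in 1.5-fold excess)
Reagents that add atoms: none
Why: Fluoride attack at silicon of 14 expels triflate to give aryne 21; the carboxylate of 20 adds through oxygen to the aryne carbon that becomes C8a, the aryl anion formed at C4a attacks the ester carbonyl through a four-membered transition state and collapse moves the acyl group from oxygen to carbon, giving the phenoxide of ynone 22, which adds to the alkyne carbon C2 and is protonated at C3 to give 23 (bonds O1–C8a, C4–C4a and O1–C2). The closest known reaction type is the fluoride-induced insertion of arynes into the C–O bond of carboxylic acids, which with alkynoic acids is known to continue to chromones and flavones. Ring C, the only ring formed, closes by 6-endo-dig oxa-Michael addition, favoured over the 5-exo-dig mode by the polarisation of the ynone and the stability of the 4-pyranone product. No stereocentre is formed. The selectivity needed is the regiochemistry of carboxylate addition to the unsymmetrical aryne: the methoxymethoxy group on the carbon next to C4a (the later O5) withdraws inductively, so the nucleophile goes to the remote, unhindered C8a and the carbanion sits at C4a, and since the oxygen delivered to C8a becomes O1 the prenyl group must end at C6 and not at C8. The excess of 14 and the high temperature are chosen so that acyl migration outruns protonation of the aryl anion.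

Step 13
Reactants: 23 5,7-bis(methoxymethoxy)-2-[4-(methoxymethoxy)-3,5-diprenylphenyl]-6-prenyl-4H-chromen-4-one
Product: 25 (2R)-5,7-bis(methoxymethoxy)-2-[4-(methoxymethoxy)-3,5-diprenylphenyl]-6-prenylchroman-4-one, via silyl enol ether 24 (not isolated)
Conditions: Cu(OAc)2 (cat.), (R)-DTBM-SEGPHOS (cat.), (EtO)2MeSiH, toluene, rt → 40 °C; then AcOH/H2O/THF
Reagents that add atoms: none
Why: Proposed new method: a bisphosphine-ligated monovalent copper hydride generated from Cu(OAc)2 and the silane should deliver hydride to C2 of the chromone enone on the face left open by the ligand, which thereby sets C2, giving a copper enolate that is silylated to 24 (this masks C4 against over-reduction and regenerates CuH) and hydrolysed on mild acidic work-up; the closest known reaction type is the CuH-catalysed asymmetric conjugate reduction of beta,beta-disubstituted cyclic enones and of 2-alkylchromones, here extended to an electron-rich 2-aryl-5,7-dialkoxychromone; the trisubstituted prenyl alkenes are not expected to undergo hydrocupration.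

Step 14
Reactants: 25 (2R)-5,7-bis(methoxymethoxy)-2-[4-(methoxymethoxy)-3,5-diprenylphenyl]-6-prenylchroman-4-one
Product: 26 (2R)-5,7-dihydroxy-2-[4-hydroxy-3,5-diprenylphenyl]-6-prenylchroman-4-one
Conditions: 3 M aq HCl, MeOH, 40 °C; neutralise to pH 6
Reagents that add atoms: none
Why: Acid-catalysed acetal methanolysis should remove all three MOM ethers without touching C2, the mild temperature and non-basic work-up being chosen to avoid phenol–prenyl cyclisation and base-induced ring-opening of the flavanone.

**Compound list**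

1 | phloroglucinol | Oc1cc(O)cc(O)c1 | starting material
2 | 3,5-bis(methoxymethoxy)phenol | COCOc1cc(O)cc(OCOC)c1 | intermediate
3 | [3,5-bis(methoxymethoxy)phenoxy]triisopropylsilane | COCOc1cc(O[Si](C(C)C)(C(C)C)C(C)C)cc(OCOC)c1 | intermediate
4 | prenyl bromide (1-bromo-3-methylbut-2-ene) | CC(C)=CCBr | starting material
5 | 2,6-bis(methoxymethoxy)-4-(triisopropylsilyloxy)phenyllithium | [Li]c1c(OCOC)cc(O[Si](C(C)C)(C(C)C)C(C)C)cc1OCOC | intermediate (not isolated)
6 | [3,5-bis(methoxymethoxy)-4-prenylphenoxy]triisopropylsilane | COCOc1cc(O[Si](C(C)C)(C(C)C)C(C)C)cc(OCOC)c1CC=C(C)C | intermediate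
7 | 3,5-bis(methoxymethoxy)-4-prenylphenol | COCOc1cc(O)cc(OCOC)c1CC=C(C)C | intermediate
8 | 3,5-bis(methoxymethoxy)-4-prenylphenyl N-isopropylcarbamate | COCOc1cc(OC(=O)NC(C)C)cc(OCOC)c1CC=C(C)C | intermediate
9 | 3,5-bis(methoxymethoxy)-4-prenylphenyl N-(tert-butyldimethylsilyl)-N-isopropylcarbamate | COCOc1cc(OC(=O)N(C(C)C)[Si](C)(C)C(C)(C)C)cc(OCOC)c1CC=C(C)C | intermediate (not isolated)
10 | 2-lithio derivative of 9 (lithium between carbamate and MOM ether) | COCOc1cc(OC(=O)N(C(C)C)[Si](C)(C)C(C)(C)C)c([Li])c(OCOC)c1CC=C(C)C | intermediate (not isolated)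
11 | 3,5-bis(methoxymethoxy)-4-prenyl-2-(trimethylsilyl)phenyl N-(tert-butyldimethylsilyl)-N-isopropylcarbamate | COCOc1cc(OC(=O)N(C(C)C)[Si](C)(C)C(C)(C)C)c([Si](C)(C)C)c(OCOC)c1CC=C(C)C | intermediate (not isolated)
12 | 3,5-bis(methoxymethoxy)-4-prenyl-2-(trimethylsilyl)phenyl N-isopropylcarbamate | COCOc1cc(OC(=O)NC(C)C)c([Si](C)(C)C)c(OCOC)c1CC=C(C)C | intermediate
13 | 3,5-bis(methoxymethoxy)-4-prenyl-2-(trimethylsilyl)phenol | COCOc1cc(O)c([Si](C)(C)C)c(OCOC)c1CC=C(C)C | intermediate (not isolated)
14 | 3,5-bis(methoxymethoxy)-4-prenyl-2-(trimethylsilyl)phenyl trifluoromethanesulfonate | COCOc1cc(OS(=O)(=O)C(F)(F)F)c([Si](C)(C)C)c(OCOC)c1CC=C(C)C | intermediate (key-step precursor)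
15 | 4-iodophenol | Oc1ccc(I)cc1 | starting material
16 | 4-iodo-2-prenylphenol | CC(C)=CCc1cc(I)ccc1O | intermediate
17 | 4-iodo-2,6-diprenylphenol | CC(C)=CCc1cc(I)cc(CC=C(C)C)c1O | intermediate
18 | 5-iodo-2-(methoxymethoxy)-1,3-diprenylbenzene | CC(C)=CCc1cc(I)cc(CC=C(C)C)c1OCOC | intermediate
19 | propiolic acid | C#CC(=O)O | starting material
20 | 3-[4-(methoxymethoxy)-3,5-diprenylphenyl]prop-2-ynoic acid | CC(C)=CCc1cc(C#CC(=O)O)cc(CC=C(C)C)c1OCOC | intermediate (key-step precursor)
21 | 3,5-bis(methoxymethoxy)-4-prenylbenzyne (triple bond across C1–C2) | COCOC1=CC#CC(OCOC)=C1CC=C(C)C | intermediate (not isolated)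
22 | 1-[6-hydroxy-2,4-bis(methoxymethoxy)-3-prenylphenyl]-3-[4-(methoxymethoxy)-3,5-diprenylphenyl]prop-2-yn-1-one | CC(C)=CCc1cc(C#CC(=O)c2c(O)cc(OCOC)c(CC=C(C)C)c2OCOC)cc(CC=C(C)C)c1OCOC | intermediate (not isolated)
23 | 5,7-bis(methoxymethoxy)-2-[4-(methoxymethoxy)-3,5-diprenylphenyl]-6-prenyl-4H-chromen-4-one | CC(C)=CCc1cc(-c2cc(=O)c3c(cc(OCOC)c(CC=C(C)C)c3OCOC)o2)cc(CC=C(C)C)c1OCOC | intermediate (key-step product)
24 | (2R)-4-[diethoxy(methyl)silyloxy]-5,7-bis(methoxymethoxy)-2-[4-(methoxymethoxy)-3,5-diprenylphenyl]-6-prenyl-2H-chromene | CC(C)=CCc1cc([C@H]2C=C(O[Si](C)(OCC)OCC)c3c(cc(OCOC)c(CC=C(C)C)c3OCOC)O2)cc(CC=C(C)C)c1OCOC | intermediate (not isolated)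
25 | (2R)-5,7-bis(methoxymethoxy)-2-[4-(methoxymethoxy)-3,5-diprenylphenyl]-6-prenylchroman-4-one | CC(C)=CCc1cc([C@H]2CC(=O)c3c(cc(OCOC)c(CC=C(C)C)c3OCOC)O2)cc(CC=C(C)C)c1OCOC | intermediate
26 | (2R)-5,7-dihydroxy-2-[4-hydroxy-3,5-diprenylphenyl]-6-prenylchroman-4-one | CC(C)=CCc1cc([C@H]2CC(=O)c3c(cc(O)c(CC=C(C)C)c3O)O2)cc(CC=C(C)C)c1O | target

**Step count and risks**

Total step count: 14. Longest linear sequence: 10 steps (steps 1–7, then 12–14).

Steps most likely to fail:

1. Step 13 (proposed new method). Hydride transfer to the electron-rich, cross-conjugated chromone may be too slow, or the ligand may discriminate poorly between the two faces of C2.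
   Fallback, setting out from 18 (together with 14) and coming back to the route at 25: the C2=C3 double bond is never made. Mizoroki–Heck coupling of 18 with acrylic acid (Pd(OAc)2, P(o-tol)3, Et3N, DMF, 90 °C) should give (E)-3-[4-(methoxymethoxy)-3,5-diprenylphenyl]prop-2-enoic acid F1. F1 and 14 under the conditions of step 12 should undergo the same aryne C–O insertion to the 2′-hydroxychalcone F2, which closes by 6-endo-trig oxa-Michael addition to the racemic flavanone tris(methoxymethyl) ether F3. Kinetic resolution of F3 by asymmetric transfer hydrogenation ([Cp*RhCl((S,S)-TsDPEN)], HCO2H/Et3N, EtOAc, rt) is expected to reduce the 2S ketone to the cis-(2S,4S)-flavan-4-ol F4 and leave (2R)-25, which is separated by chromatography.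

2. Step 12. The aryl anion may be protonated before acyl transfer (ending at the aryl ester), the propiolate may decarboxylate at 125 °C, the aryne may be consumed by ene reaction with a prenyl group, or the phenoxide may close in the 5-exo sense.
   Fallback, setting out from 8 and 20 and coming back to the route at 23: the C4–C4a bond is made by directed metalation instead of an aryne. 20 is converted into its N-methoxy-N-methylamide F5 (MeNH(OMe)·HCl, EDC·HCl, i-Pr2NEt, CH2Cl2). 8 is N-silylated and lithiated as in step 6 to give 10, which is acylated by F5 at −78 °C to the N-silyl keto carbamate F6; this is hydrolysed on work-up to the keto carbamate F7. DBU/Et2NH in MeCN then cleaves the carbamate as in step 7 and releases the phenoxide of 22, which under these secondary-amine conditions is expected to close in the 6-endo sense to 23. The regiochemistry is again fixed by the symmetry of 8.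

3. Step 14. Protic acid may add a phenol across a neighbouring prenyl double bond, or reversible ring-opening at C2 may erode the enantiomeric purity.
   Fallback, setting out from 25 and coming back to the route at 26: the acetals are exchanged for silyl ethers under aprotic, buffered conditions instead of being solvolysed. TMSOTf and 2,2′-bipyridyl in CH2Cl2 at 0 °C should convert the three aryl MOM ethers into the tris(trimethylsilyl) ether F8, which is hydrolysed by water at neutral pH to 26.

Further compounds
F1 | step 13 | (E)-3-[4-(methoxymethoxy)-3,5-diprenylphenyl]prop-2-enoic acid | CC(C)=CCc1cc(/C=C/C(=O)O)cc(CC=C(C)C)c1OCOC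
F2 | step 13 | (E)-1-[6-hydroxy-2,4-bis(methoxymethoxy)-3-prenylphenyl]-3-[4-(methoxymethoxy)-3,5-diprenylphenyl]prop-2-en-1-one | CC(C)=CCc1cc(/C=C/C(=O)c2c(O)cc(OCOC)c(CC=C(C)C)c2OCOC)cc(CC=C(C)C)c1OCOC
F3 | step 13 | racemic 5,7-bis(methoxymethoxy)-2-[4-(methoxymethoxy)-3,5-diprenylphenyl]-6-prenylchroman-4-one | CC(C)=CCc1cc(C2CC(=O)c3c(cc(OCOC)c(CC=C(C)C)c3OCOC)O2)cc(CC=C(C)C)c1OCOC
F4 | step 13 | (2S,4S)-5,7-bis(methoxymethoxy)-2-[4-(methoxymethoxy)-3,5-diprenylphenyl]-6-prenylchroman-4-ol | CC(C)=CCc1cc([C@@H]2C[C@H](O)c3c(cc(OCOC)c(CC=C(C)C)c3OCOC)O2)cc(CC=C(C)C)c1OCOC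
F5 | step 12 | N-methoxy-N-methyl-3-[4-(methoxymethoxy)-3,5-diprenylphenyl]prop-2-ynamide | CC(C)=CCc1cc(C#CC(=O)N(C)OC)cc(CC=C(C)C)c1OCOC
F6 | step 12 | 3,5-bis(methoxymethoxy)-2-{3-[4-(methoxymethoxy)-3,5-diprenylphenyl]prop-2-ynoyl}-4-prenylphenyl N-(tert-butyldimethylsilyl)-N-isopropylcarbamate | CC(C)=CCc1cc(C#CC(=O)c2c(OC(=O)N(C(C)C)[Si](C)(C)C(C)(C)C)cc(OCOC)c(CC=C(C)C)c2OCOC)cc(CC=C(C)C)c1OCOC
F7 | step 12 | 3,5-bis(methoxymethoxy)-2-{3-[4-(methoxymethoxy)-3,5-diprenylphenyl]prop-2-ynoyl}-4-prenylphenyl N-isopropylcarbamate | CC(C)=CCc1cc(C#CC(=O)c2c(OC(=O)NC(C)C)cc(OCOC)c(CC=C(C)C)c2OCOC)cc(CC=C(C)C)c1OCOC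
F8 | step 14 | (2R)-5,7-bis(trimethylsilyloxy)-2-[3,5-diprenyl-4-(trimethylsilyloxy)phenyl]-6-prenylchroman-4-one | CC(C)=CCc1cc([C@H]2CC(=O)c3c(cc(O[Si](C)(C)C)c(CC=C(C)C)c3O[Si](C)(C)C)O2)cc(CC=C(C)C)c1O[Si](C)(C)C
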